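## Retrosynthetic overview

- The target is a 2H-chromene: ring C (pyran; O1, C2, C3, C4, C4a, C8a) is fused to ring A, which carries the acyl chain to ring B at C6, a hydroxyl at C7 and a prenyl group at C8. Ring C is disconnected last, at C4–C4a and O1–C2 (condensation of a phenol with 3-methylbut-2-enal, then oxa-6π closure), together with the C8–prenyl bond (aromatic Claisen shift) in the same flask.
- Enabling feature: O1 on C8a is flanked on ring A by C8 and C4a, the two carbons that carry the two C5 units. A 1,1-dimethylallyl group parked on that oxygen can be shifted to C8, which frees the hydroxyl that then builds ring C at C4a, the only ortho position left. The hydrogen bond between C7–OH and the C6 ketone steers the shift to C8 and keeps that hydroxyl out of play.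
- The precursor, a tert-allyl aryl ether, comes from the trihydroxydihydrochalcone by O-propargylation of its most acidic phenol and semi-hydrogenation. The dihydrochalcone comes from resorcinol and 3-(4-hydroxyphenyl)propanoic acid by Friedel–Crafts acylation.
- Ring order: rings A and B are bought with the starting materials; ring C is the only ring made and closes last. No protecting group is used.

Key step: step 4

Remark on the chemistry: the target has no stereocentre; primed locants C1' to C6' denote ring A of the open-chain ketones (C1' bears the acyl group), and C3', C4' and C5' become C8, C8a and C4a of the chromene.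

## Route

Step 1
Reactants: 1 resorcinol; 2 3-(4-hydroxyphenyl)propanoic acid
Product: 3 1-(2,4-dihydroxyphenyl)-3-(4-hydroxyphenyl)propan-1-one
Conditions: BF3·OEt2 (solvent), 85 °C; then aq. NaOAc
Reagents that add atoms: none
Why: Friedel–Crafts (Nencki-type) C-acylation of the electron-rich resorcinol by the BF3-activated carboxylic acid should occur at C4, para to one hydroxyl and ortho to the other, and stop after one acylation because the new ketone deactivates the ring, while the less electron-rich ring of 2 does not compete.

Step 2
Reactants: 3 1-(2,4-dihydroxyphenyl)-3-(4-hydroxyphenyl)propan-1-one; 4 3-chloro-3-methylbut-1-yne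
Product: 5 1-[2-hydroxy-4-(2-methylbut-3-yn-2-yloxy)phenyl]-3-(4-hydroxyphenyl)propan-1-one
Conditions: K2CO3 (1.2 equiv), KI (10 mol %), CuI (5 mol %), acetone, 55 °C
Reagents that add atoms: none
Why: Copper-assisted Williamson-type etherification with the tertiary propargylic chloride: the weak base ionizes only the most acidic phenol, the C4' hydroxyl para to the ketone, whereas the C2' hydroxyl is held in a hydrogen bond to the carbonyl and the ring-B phenol is about two pKa units less acidic.

Step 3
Reactants: 5 1-[2-hydroxy-4-(2-methylbut-3-yn-2-yloxy)phenyl]-3-(4-hydroxyphenyl)propan-1-one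
Product: 6 1-[2-hydroxy-4-(2-methylbut-3-en-2-yloxy)phenyl]-3-(4-hydroxyphenyl)propan-1-one
Conditions: H2 (1 atm), Pd on CaCO3 poisoned with Pb(OAc)2 (Lindlar catalyst), quinoline, EtOAc, rt
Reagents that add atoms: none
Why: Lindlar semi-hydrogenation: on the lead-poisoned palladium surface the terminal alkyne is reduced to the vinyl group much faster than the resulting alkene, and the aryl ketone, the phenols and the allylic C–O bond are left alone if the uptake is stopped at one equivalent of H2.

Step 4
Reactants: 6 1-[2-hydroxy-4-(2-methylbut-3-en-2-yloxy)phenyl]-3-(4-hydroxyphenyl)propan-1-one; 7 3-methylbut-2-enal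
Product: 10 3-(4-hydroxyphenyl)-1-[7-hydroxy-2,2-dimethyl-8-(3-methylbut-2-en-1-yl)-2H-chromen-6-yl]propan-1-one (target), via prenylated triol 8 (not isolated), via ortho-quinone methide 9 (not isolated)
Conditions: xylene, 130 °C; then 7 (3 equiv), ethylenediamine diacetate (20 mol %), 130 °C, sealed tube
Reagents that add atoms: none
Why: Heating 6 triggers the aromatic Claisen rearrangement ([3,3] shift of the aryl 1,1-dimethylallyl ether), which moves the C5 unit from the C4' oxygen to C3' as a linear prenyl group and, after enolization, leaves 8 with that oxygen as a free phenol; the amine salt then catalyses the Knoevenagel-type condensation of 7 with C5' of 8 (C–C bond formation ortho to the free hydroxyl, loss of water), which gives the ortho-quinone methide 9. The closest known reactions are the Claisen rearrangement of 4-(1,1-dimethylallyloxy)-2-hydroxyaryl ketones to the 3-prenyl compounds and the amine-salt- or pyridine-mediated chromenylation of acylresorcinols with 3-methylbut-2-enal (formal [3+3] annulation), here run back to back in one flask. Ring C closes by a thermally allowed, disrotatory oxa-6π electrocyclization of the 1-oxatriene in 9, which forms the O1–C2 bond and restores the aromaticity of ring A. No stereocentre is formed, and the ring alkene C3=C4 can only be cis. The step needs site selectivity twice: the Claisen shift must go to C3' and not to C5', which the hydrogen bond between C2'–OH and the ketone should secure by fixing the double-bond character in the C3'–C4' bond, and the condensation must then take C5', which is the only free position ortho to a free, non-chelated hydroxyl once C3' carries the prenyl group. The chelated C2' hydroxyl and the simple phenol of ring B are too weak as carbon nucleophiles to condense with the enal, so no protecting group is needed.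

## Compound list

1 | resorcinol (benzene-1,3-diol) | Oc1cccc(O)c1 | starting material
2 | 3-(4-hydroxyphenyl)propanoic acid | OC(=O)CCc1ccc(O)cc1 | starting material
3 | 1-(2,4-dihydroxyphenyl)-3-(4-hydroxyphenyl)propan-1-one | O=C(CCc1ccc(O)cc1)c1ccc(O)cc1O | intermediate
4 | 3-chloro-3-methylbut-1-yne | CC(C)(Cl)C#C | starting material
5 | 1-[2-hydroxy-4-(2-methylbut-3-yn-2-yloxy)phenyl]-3-(4-hydroxyphenyl)propan-1-one | C#CC(C)(C)Oc1ccc(C(=O)CCc2ccc(O)cc2)c(O)c1 | intermediate
6 | 1-[2-hydroxy-4-(2-methylbut-3-en-2-yloxy)phenyl]-3-(4-hydroxyphenyl)propan-1-one | C=CC(C)(C)Oc1ccc(C(=O)CCc2ccc(O)cc2)c(O)c1 | intermediate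
7 | 3-methylbut-2-enal | CC(C)=CC=O | starting material
8 | 1-[2,4-dihydroxy-3-(3-methylbut-2-en-1-yl)phenyl]-3-(4-hydroxyphenyl)propan-1-one | CC(C)=CCc1c(O)ccc(C(=O)CCc2ccc(O)cc2)c1O | intermediate
9 | (6Z)-3-hydroxy-4-[3-(4-hydroxyphenyl)propanoyl]-6-(3-methylbut-2-en-1-ylidene)-2-(3-methylbut-2-en-1-yl)cyclohexa-2,4-dien-1-one | O=C1/C(=C\C=C(C)C)C=C(C(=O)CCc2ccc(O)cc2)C(O)=C1CC=C(C)C | intermediate
10 | 3-(4-hydroxyphenyl)-1-[7-hydroxy-2,2-dimethyl-8-(3-methylbut-2-en-1-yl)-2H-chromen-6-yl]propan-1-one | CC(C)=CCc1c(O)c(C(=O)CCc2ccc(O)cc2)cc2c1OC(C)(C)C=C2 | target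

## Summary and risks

Total step count: 4. Longest linear sequence: 4 steps (from 1 and 2 to 10).

Steps most likely to fail:

**Step 4.** The second stage may stall: condensation of the enal at the hindered position C5' can be slower than self-condensation of the enal. The fallback delivers the second C5 unit through the oxygen instead of from outside. It sets out from 6, which is heated alone (N,N-diethylaniline, 130 °C) and worked up to isolate the Claisen product 8. The C4' hydroxyl of 8, its most acidic one, is etherified with 4 (K2CO3, KI cat., CuI cat., acetone, 55 °C) to give 1-[2-hydroxy-3-(3-methylbut-2-en-1-yl)-4-(2-methylbut-3-yn-2-yloxy)phenyl]-3-(4-hydroxyphenyl)propan-1-one F1. Heating F1 (xylene, 140 °C) should bring about the aryl propargyl ether Claisen shift to C5', the only open ortho position, and enolization to the allenylphenol 1-[2,4-dihydroxy-5-(3-methylbuta-1,2-dien-1-yl)-3-(3-methylbut-2-en-1-yl)phenyl]-3-(4-hydroxyphenyl)propan-1-one F2. A 1,5-hydrogen shift then leads to the same ortho-quinone methide 9 and oxa-6π closure, so the route is rejoined at 10.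

**Step 2.** Site selectivity may be lost, with the ring-B phenol etherified alongside the C4' phenol. The fallback uses temporary silyl protection and sets out from 3. TBSCl (2.2 equiv), imidazole and DMF silylate the two non-chelated phenols to give 3-[4-(tert-butyldimethylsilyloxy)phenyl]-1-[4-(tert-butyldimethylsilyloxy)-2-hydroxyphenyl]propan-1-one F3. Brief methanolysis (K2CO3 cat., MeOH, 0 °C) should cleave only the electron-poor aryl silyl ether para to the ketone and give 3-[4-(tert-butyldimethylsilyloxy)phenyl]-1-(2,4-dihydroxyphenyl)propan-1-one F4. Etherification of its only free non-chelated hydroxyl with 4 under the conditions of step 2 gives 3-[4-(tert-butyldimethylsilyloxy)phenyl]-1-[2-hydroxy-4-(2-methylbut-3-yn-2-yloxy)phenyl]propan-1-one F5. Bu4NF buffered with AcOH (THF, 0 °C) removes the silyl group and the route is rejoined at 5.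

**Step 3.** Over-reduction of the new vinyl group to an ethyl group may occur; the saturated ether cannot rearrange and is hard to separate. The fallback needs no alkyne and no hydrogenation. It sets out from 3, which is etherified directly with tert-butyl 2-methylbut-3-en-2-yl carbonate (1.05 equiv) and Pd(PPh3)4 (5 mol %) in THF at 0 °C. This is a decarboxylative allylic etherification of the Tsuji–Trost type, in which the phenoxide of the most acidic hydroxyl attacks the more substituted end of the allyl ligand on palladium. It bypasses 5 and rejoins the route at 6, and no compound outside the list is made (F0).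

Further compounds
F1 | step 4 | 1-[2-hydroxy-3-(3-methylbut-2-en-1-yl)-4-(2-methylbut-3-yn-2-yloxy)phenyl]-3-(4-hydroxyphenyl)propan-1-one | C#CC(C)(C)Oc1c(CC=C(C)C)c(O)c(C(=O)CCc2ccc(O)cc2)cc1
F2 | step 4 | 1-[2,4-dihydroxy-5-(3-methylbuta-1,2-dien-1-yl)-3-(3-methylbut-2-en-1-yl)phenyl]-3-(4-hydroxyphenyl)propan-1-one | CC(C)=C=Cc1cc(C(=O)CCc2ccc(O)cc2)c(O)c(CC=C(C)C)c1O
F3 | step 2 | 3-[4-(tert-butyldimethylsilyloxy)phenyl]-1-[4-(tert-butyldimethylsilyloxy)-2-hydroxyphenyl]propan-1-one | CC(C)(C)[Si](C)(C)Oc1ccc(CCC(=O)c2ccc(O[Si](C)(C)C(C)(C)C)cc2O)cc1
F4 | step 2 | 3-[4-(tert-butyldimethylsilyloxy)phenyl]-1-(2,4-dihydroxyphenyl)propan-1-one | CC(C)(C)[Si](C)(C)Oc1ccc(CCC(=O)c2ccc(O)cc2O)cc1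
F5 | step 2 | 3-[4-(tert-butyldimethylsilyloxy)phenyl]-1-[2-hydroxy-4-(2-methylbut-3-yn-2-yloxy)phenyl]propan-1-one | CC(C)(C)[Si](C)(C)Oc1ccc(CCC(=O)c2ccc(OC(C)(C)C#C)cc2O)cc1
F0 | step 3 | none | none
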